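**Strategy.** The route rests on disconnecting the C2–C1′ bond of the flavan. Ring C is not cyclised from a chalcone or a diarylpropanol but comes, with ring A, from the flat coumarin scopoletin (6-OMe and 7-OH already in place). Its lactone carbon is turned into a 2-ethoxy acetal. The key step ionises this to the aromatic 1-benzopyrylium ion and adds the unprenylated B-ring aryl boronate to C2 under a chiral diol-acid/lanthanide catalyst, joining the two halves and setting the only stereocentre at once. It exploits the position of C2 between O1 and the aryl group. Both prenyl groups then arrive by one double aromatic Claisen rearrangement from O7 and O3′.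

Key step: step 6

Assumption: the sense of induction of the tartaric-acid-derived catalyst with this acetal/boronate pair is not predicted here. Both antipodes are available from L- and D-tartaric acid, and the one that gives 2S (checked on flavan 13) is used.
Remark: the catalyst of step 6 and the allyl carbonate of step 8 are not numbered; each is made in one or two routine steps from tartaric acid and from 2-methylbut-3-en-2-ol.

Step 1
Reactants: 1 scopoletin (7-hydroxy-6-methoxy-2H-chromen-2-one)
Product: 2 7-(benzyloxy)-6-methoxy-2H-chromen-2-one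
Conditions: BnBr, K2CO3, DMF, rt
Reagents that add atoms: benzyl bromide, BrCc1ccccc1
Why: Williamson O-benzylation of the only phenol under mild carbonate base, which the lactone tolerates at room temperature.

Step 2
Reactants: 2 7-(benzyloxy)-6-methoxy-2H-chromen-2-one
Product: 4 7-(benzyloxy)-2-ethoxy-6-methoxy-2H-chromene (racemic), via lactol 3 (not isolated)
Conditions: DIBAL-H (1.1 equiv), CH2Cl2, −78 °C; Rochelle salt work-up; crude 3, EtOH, PPTS (cat.), rt; Et3N quench
Reagents that add atoms: ethanol, CCO
Why: Lactone half-reduction with DIBAL-H stops at the aluminium hemiacetal at −78 °C, and the lactol then undergoes acid-catalysed acetalisation through the 7-alkoxy-stabilised benzopyrylium ion, trapped by ethanol at C2 (the acetal centre is racemic and is ionised again in step 6).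

Step 3
Reactants: 5 2-(benzyloxy)phenol
Product: 6 2-(benzyloxy)-4-bromophenol
Conditions: NBS (1.0 equiv), MeCN, −10 → 0 °C
Reagents that add atoms: N-bromosuccinimide, O=C1CCC(=O)N1Br
Why: Electrophilic aromatic bromination goes para to the free hydroxyl, the stronger donor, as with guaiacol, which places Br para to the future O4′ and meta to the future O3′.

Step 4
Reactants: 6 2-(benzyloxy)-4-bromophenol
Product: 7 2-(benzyloxy)-4-bromo-1-(methoxymethoxy)benzene
Conditions: MOMCl, i-Pr2NEt, CH2Cl2, 0 °C → rt
Reagents that add atoms: chloromethyl methyl ether, COCCl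
Why: Phenol O-alkylation to the MOM acetal, a group that does not migrate between catechol oxygens and is a para donor that keeps the aryl group nucleophilic in step 6.

Step 5
Reactants: 7 2-(benzyloxy)-4-bromo-1-(methoxymethoxy)benzene
Product: 10 [3-(benzyloxy)-4-(methoxymethoxy)phenyl]boronic acid, via aryllithium 8 (not isolated), via lithium triisopropoxyborate 9 (not isolated)
Conditions: n-BuLi, THF, −78 °C; B(Oi-Pr)3, −78 °C → rt; aq. NH4Cl, 1 M HCl to pH 5–6
Reagents that add atoms: triisopropyl borate, CC(C)OB(OC(C)C)OC(C)C; water, O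
Why: Lithiation–borylation, in which bromine–lithium exchange at −78 °C outruns ortho-lithiation next to OMOM and the borate is hydrolysed at a pH the MOM ether survives.

Step 6
Reactants: 4 7-(benzyloxy)-2-ethoxy-6-methoxy-2H-chromene (racemic); 10 [3-(benzyloxy)-4-(methoxymethoxy)phenyl]boronic acid
Product: 12 (2S)-7-(benzyloxy)-2-[3-(benzyloxy)-4-(methoxymethoxy)phenyl]-6-methoxy-2H-chromene, via diethyl arylboronate 11 (not isolated)
Conditions: 10, EtOH/toluene azeotrope, 4 Å MS (→ 11); then 4, tartaric-acid-derived α,β-dihydroxy acid mono-amide catalyst (10 mol %), Yb(OTf)3 (5 mol %), EtOAc, −20 → 4 °C, dark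
Reagents that add atoms: none
Why: The diol-acid catalyst exchanges onto boron of 11 to give a chiral, more Lewis-acidic dioxaborolane, which together with Yb(OTf)3 ionises acetal 4 to the aromatic 7-benzyloxy-6-methoxy-1-benzopyrylium ion; the departing ethoxide binds boron and the resulting chiral aryl ate complex hands its ipso carbon to C2 inside the contact ion pair. The closest known reaction type is the chiral Brønsted acid/lanthanide triflate co-catalysed enantioselective addition of alkenyl and electron-rich aryl boronates to 2-alkoxy-2H-chromenes (a Petasis-type boronate addition to a pyrylium ion). No ring is closed, since ring C arrives intact from the coumarin and only the C2–C1′ bond is formed. The new stereocentre C2 is set under catalyst control, the tartrate-derived ligand on boron choosing the face of the planar cation, and the catalyst antipode used is the one that gives 2S. The step needs C2 over C4 attack, which delivery from boron held where the ethoxide left (next to O1) should secure, and a fast aryl transfer, which the para-OMOM donor and the absence of an ortho substituent on the boronate (the 2′-prenyl group is deferred to step 9) should secure. Bn and MOM ethers should tolerate 5 mol % lanthanide triflate at or below 4 °C, and 12 is kept cold and dark and hydrogenated at once because 2H-chromenes can racemise by oxa-6π ring opening.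

Step 7
Reactants: 12 (2S)-7-(benzyloxy)-2-[3-(benzyloxy)-4-(methoxymethoxy)phenyl]-6-methoxy-2H-chromene
Product: 13 (2S)-2-[3-hydroxy-4-(methoxymethoxy)phenyl]-6-methoxy-3,4-dihydro-2H-chromen-7-ol
Conditions: H2 (1 atm), 10% Pd/C, EtOAc–EtOH, rt
Reagents that add atoms: none
Why: Heterogeneous hydrogenation saturates the cis-disubstituted C3=C4 alkene and hydrogenolyses both primary benzyl aryl ethers in one operation, while the secondary cyclic C2–O1 ether of a flavan is cleaved far more slowly, so C2 stays S and the racemisation channel is closed.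

Step 8
Reactants: 13 (2S)-2-[3-hydroxy-4-(methoxymethoxy)phenyl]-6-methoxy-3,4-dihydro-2H-chromen-7-ol
Product: 14 (2S)-6-methoxy-2-[4-(methoxymethoxy)-3-(2-methylbut-3-en-2-yloxy)phenyl]-7-(2-methylbut-3-en-2-yloxy)-3,4-dihydro-2H-chromene
Conditions: isobutyl 2-methylbut-3-en-2-yl carbonate (3 equiv), Pd(PPh3)4 (5 mol %), 4 Å MS, THF, 0 °C, short reaction time
Reagents that add atoms: isobutyl 2-methylbut-3-en-2-yl carbonate, CC(C)COC(=O)OC(C)(C)C=C
Why: Decarboxylative Tsuji–Trost O-allylation, in which each phenoxide attacks the more substituted terminus of the π-(1,1-dimethylallyl)palladium complex under kinetic control to give the tertiary ethers at O7 and O3′ while O4′ stays masked as MOM.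

Step 9
Reactants: 14 (2S)-6-methoxy-2-[4-(methoxymethoxy)-3-(2-methylbut-3-en-2-yloxy)phenyl]-7-(2-methylbut-3-en-2-yloxy)-3,4-dihydro-2H-chromene
Product: 15 (2S)-2-[3-hydroxy-4-(methoxymethoxy)-2-(3-methylbut-2-en-1-yl)phenyl]-6-methoxy-8-(3-methylbut-2-en-1-yl)-3,4-dihydro-2H-chromen-7-ol
Conditions: PhNEt2, 120 °C, Ar
Reagents that add atoms: none
Why: Double aromatic Claisen rearrangement ([3,3]), in which each ether can deliver a prenyl group productively only to its one hydrogen-bearing ortho carbon (C8, since C6 carries OMe and the para carbon C4a is the ring fusion; C2′, since C4′ carries OMOM) before tautomerising to the phenol, with C2 not involved.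

Step 10
Reactants: 15 (2S)-2-[3-hydroxy-4-(methoxymethoxy)-2-(3-methylbut-2-en-1-yl)phenyl]-6-methoxy-8-(3-methylbut-2-en-1-yl)-3,4-dihydro-2H-chromen-7-ol
Product: 17 (2S)-2-[3,4-dihydroxy-2-(3-methylbut-2-en-1-yl)phenyl]-6-methoxy-8-(3-methylbut-2-en-1-yl)-3,4-dihydro-2H-chromen-7-ol (CNP0214453.1), via tris(trimethylsilyl) ether 16 (not isolated)
Conditions: TMSOTf (5 equiv), 2,2′-bipyridyl (7 equiv), MeCN, 0 °C → rt; then H2O, aq. NaHCO3, MeOH
Reagents that add atoms: none
Why: Buffered silyl triflate cleavage of the aryl MOM ether to the aryl silyl ether followed by hydrolysis, a non-protic deprotection that should avoid acid-catalysed cyclisation of the ortho-prenylphenols to 2,2-dimethylchromans and ionisation of the C2–O1 bond.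

**Compound list**

1 | scopoletin (7-hydroxy-6-methoxy-2H-chromen-2-one) | COc1cc2ccc(=O)oc2cc1O | starting material
2 | 7-(benzyloxy)-6-methoxy-2H-chromen-2-one | COc1cc2ccc(=O)oc2cc1OCc1ccccc1 | intermediate
3 | 7-(benzyloxy)-6-methoxy-2H-chromen-2-ol (lactol, racemic, not isolated) | COc1cc2C=CC(O)Oc2cc1OCc1ccccc1 | intermediate
4 | 7-(benzyloxy)-2-ethoxy-6-methoxy-2H-chromene (racemic) | CCOC1C=Cc2cc(OC)c(OCc3ccccc3)cc2O1 | intermediate
5 | 2-(benzyloxy)phenol | Oc1ccccc1OCc1ccccc1 | starting material
6 | 2-(benzyloxy)-4-bromophenol | Oc1ccc(Br)cc1OCc1ccccc1 | intermediate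
7 | 2-(benzyloxy)-4-bromo-1-(methoxymethoxy)benzene | COCOc1ccc(Br)cc1OCc1ccccc1 | intermediate
8 | [3-(benzyloxy)-4-(methoxymethoxy)phenyl]lithium (not isolated) | [Li]c1ccc(OCOC)c(OCc2ccccc2)c1 | intermediate
9 | lithium [3-(benzyloxy)-4-(methoxymethoxy)phenyl]triisopropoxyborate (not isolated) | [Li+].CC(C)O[B-](OC(C)C)(OC(C)C)c1ccc(OCOC)c(OCc2ccccc2)c1 | intermediate
10 | [3-(benzyloxy)-4-(methoxymethoxy)phenyl]boronic acid | OB(O)c1ccc(OCOC)c(OCc2ccccc2)c1 | intermediate
11 | diethyl [3-(benzyloxy)-4-(methoxymethoxy)phenyl]boronate (not isolated) | CCOB(OCC)c1ccc(OCOC)c(OCc2ccccc2)c1 | intermediate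
12 | (2S)-7-(benzyloxy)-2-[3-(benzyloxy)-4-(methoxymethoxy)phenyl]-6-methoxy-2H-chromene | COc1cc2c(cc1OCc1ccccc1)O[C@H](c1ccc(OCOC)c(OCc3ccccc3)c1)C=C2 | intermediate
13 | (2S)-2-[3-hydroxy-4-(methoxymethoxy)phenyl]-6-methoxy-3,4-dihydro-2H-chromen-7-ol | COc1cc2c(cc1O)O[C@H](c1ccc(OCOC)c(O)c1)CC2 | intermediate
14 | (2S)-6-methoxy-2-[4-(methoxymethoxy)-3-(2-methylbut-3-en-2-yloxy)phenyl]-7-(2-methylbut-3-en-2-yloxy)-3,4-dihydro-2H-chromene | COc1cc2c(cc1OC(C)(C)C=C)O[C@H](c1ccc(OCOC)c(OC(C)(C)C=C)c1)CC2 | intermediate
15 | (2S)-2-[3-hydroxy-4-(methoxymethoxy)-2-(3-methylbut-2-en-1-yl)phenyl]-6-methoxy-8-(3-methylbut-2-en-1-yl)-3,4-dihydro-2H-chromen-7-ol | COc1cc2c(c(CC=C(C)C)c1O)O[C@H](c1ccc(OCOC)c(O)c1CC=C(C)C)CC2 | intermediate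
16 | tris(trimethylsilyl) ether of the target (7-O, 3′-O, 4′-O; not isolated) | COc1cc2c(c(CC=C(C)C)c1O[Si](C)(C)C)O[C@H](c1ccc(O[Si](C)(C)C)c(O[Si](C)(C)C)c1CC=C(C)C)CC2 | intermediate
17 | (2S)-2-[3,4-dihydroxy-2-(3-methylbut-2-en-1-yl)phenyl]-6-methoxy-8-(3-methylbut-2-en-1-yl)-3,4-dihydro-2H-chromen-7-ol (CNP0214453.1) | COc1cc2c(c(CC=C(C)C)c1O)O[C@H](c1ccc(O)c(O)c1CC=C(C)C)CC2 | target

**Step count.** Total: 10 steps. Longest linear sequence: 8 steps (steps 3–10, from 2-(benzyloxy)phenol 5); the scopoletin branch (steps 1–2) joins at step 6.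

**Steps most likely to fail**

Step 6. Facial discrimination in the ion pair may be insufficient with so strongly stabilised a 6,7-dioxygenated pyrylium ion, and hydride transfer from C2–H of the product to unreacted cation may erode the yield. The fallback sets out from 4 and 10 and gives up asymmetric arylation for a stereoconvergent reduction. A nickel(0)-catalysed C–O arylation of the acetal with the boronic acid (Ni(cod)2, PPh3, dioxane/t-AmOH) should give racemic 7-(benzyloxy)-2-[3-(benzyloxy)-4-(methoxymethoxy)phenyl]-6-methoxy-2H-chromene F1. A ruthenium hydride (RuHCl(CO)(PPh3)3, toluene, 80 °C) should then isomerise this cyclic allyl aryl ether to the enol ether 7-(benzyloxy)-2-[3-(benzyloxy)-4-(methoxymethoxy)phenyl]-6-methoxy-4H-chromene F2, erasing the stereocentre so that both enantiomers converge on one achiral alkene. Iridium/chiral N,P-ligand (PHOX-type) asymmetric hydrogenation of this 2-aryl-4H-chromene should give (2S)-7-(benzyloxy)-2-[3-(benzyloxy)-4-(methoxymethoxy)phenyl]-6-methoxy-3,4-dihydro-2H-chromene F3. Hydrogenolysis (H2, Pd/C) then brings the material back to the route at 13.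

Step 9. On ring B the shift into the crowded C2′ position may lose to migration onto C4′ followed by a Cope shift to the para carbon C6′, and the tertiary ethers may shed isoprene before they rearrange. The fallback sets out from 13 and uses primary allyl ethers, which are smaller and cannot eliminate. Allylation (allyl bromide, K2CO3, DMF) should give (2S)-6-methoxy-2-[4-(methoxymethoxy)-3-(prop-2-en-1-yloxy)phenyl]-7-(prop-2-en-1-yloxy)-3,4-dihydro-2H-chromene F4. Thermal Claisen rearrangement (PhNEt2, 190 °C) should give (2S)-2-[3-hydroxy-4-(methoxymethoxy)-2-(prop-2-en-1-yl)phenyl]-6-methoxy-8-(prop-2-en-1-yl)-3,4-dihydro-2H-chromen-7-ol F5. Double cross-metathesis with 2-methylbut-2-ene (Grubbs second-generation catalyst, CH2Cl2, 40 °C) turns both allyl groups into prenyl groups and comes back to the route at 15.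

Step 8. Palladium can re-ionise the tertiary ethers once formed, letting them drift to the linear prenyl ethers (which would rearrange to the wrong, reverse-prenylated carbon skeleton), and the hindered O3′ may alkylate incompletely. The fallback sets out from 13 and forms the tertiary C–O bonds by copper-catalysed propargylation. Treatment with 3-chloro-3-methylbut-1-yne, DBU and catalytic CuCl2 (MeCN, 0 °C) should give (2S)-6-methoxy-2-[4-(methoxymethoxy)-3-(2-methylbut-3-yn-2-yloxy)phenyl]-7-(2-methylbut-3-yn-2-yloxy)-3,4-dihydro-2H-chromene F6. Lindlar semi-hydrogenation (H2, Pd/CaCO3/Pb, quinoline, EtOAc) then comes back to the route at 14.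

**Further compounds**

F1 | step 6 | 7-(benzyloxy)-2-[3-(benzyloxy)-4-(methoxymethoxy)phenyl]-6-methoxy-2H-chromene (racemic) | COc1cc2c(cc1OCc1ccccc1)OC(c1ccc(OCOC)c(OCc3ccccc3)c1)C=C2
F2 | step 6 | 7-(benzyloxy)-2-[3-(benzyloxy)-4-(methoxymethoxy)phenyl]-6-methoxy-4H-chromene | COc1cc2c(cc1OCc1ccccc1)OC(c1ccc(OCOC)c(OCc3ccccc3)c1)=CC2
F3 | step 6 | (2S)-7-(benzyloxy)-2-[3-(benzyloxy)-4-(methoxymethoxy)phenyl]-6-methoxy-3,4-dihydro-2H-chromene | COc1cc2c(cc1OCc1ccccc1)O[C@H](c1ccc(OCOC)c(OCc3ccccc3)c1)CC2
F4 | step 9 | (2S)-6-methoxy-2-[4-(methoxymethoxy)-3-(prop-2-en-1-yloxy)phenyl]-7-(prop-2-en-1-yloxy)-3,4-dihydro-2H-chromene | COc1cc2c(cc1OCC=C)O[C@H](c1ccc(OCOC)c(OCC=C)c1)CC2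
F5 | step 9 | (2S)-2-[3-hydroxy-4-(methoxymethoxy)-2-(prop-2-en-1-yl)phenyl]-6-methoxy-8-(prop-2-en-1-yl)-3,4-dihydro-2H-chromen-7-ol | COc1cc2c(c(CC=C)c1O)O[C@H](c1ccc(OCOC)c(O)c1CC=C)CC2
F6 | step 8 | (2S)-6-methoxy-2-[4-(methoxymethoxy)-3-(2-methylbut-3-yn-2-yloxy)phenyl]-7-(2-methylbut-3-yn-2-yloxy)-3,4-dihydro-2H-chromene | COc1cc2c(cc1OC(C)(C)C#C)O[C@H](c1ccc(OCOC)c(OC(C)(C)C#C)c1)CC2
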